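**Retrosynthetic overview**
- Last bond: the C5–O bond of ring A, made by carbonyl-directed C5–H lithiation, borate trapping and oxidation of 3,6,7,8-tetramethoxy-2-(3-methoxyphenyl)chromen-4-one (the new step).
- Ring C, the only ring formed: C-aroylation of 1-(2-hydroxy-3,4,5-trimethoxyphenyl)-2-methoxyethanone with 3-methoxybenzoyl chloride, then acid cyclodehydration (O1–C2 bond). The 3-OMe arrives with the methoxyacetyl unit.
- That ketone: chelation-controlled ortho-demethylation of the tetramethoxyphenyl methoxymethyl ketone, which comes from ortho-lithiated 1,2,3,4-tetramethoxybenzene and the Weinreb amide of methoxyacetic acid.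
- Ring order: rings A and B are bought as benzenes, ring C is closed in step 3, and the last oxygen goes onto ring A in step 4.

Assumption: the target has no stereocentre and no stereogenic double bond, so it is achiral and "single enantiomer" means the compound as drawn.

**Step 1**
Reactants: 1 1,2,3,4-tetramethoxybenzene; 2 N,2-dimethoxy-N-methylacetamide
Product: 4 2-methoxy-1-(2,3,4,5-tetramethoxyphenyl)ethan-1-one, via aryllithium 3 (not isolated)
Conditions: n-BuLi (1.1 equiv), TMEDA (1.1 equiv), THF, 0 °C, 1 h; then 2 (1.2 equiv), −78 °C → rt; then 1 M HCl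
Reagents that add atoms: none
Why: Directed ortho-metalation puts lithium on the only type of ring C–H of 1, and the aryllithium adds once to the Weinreb amide because the chelated tetrahedral adduct survives until work-up (Weinreb ketone synthesis), which avoids the decarbonylation that troubles Friedel–Crafts reactions of methoxyacetyl chloride; no stereocentre is formed.

**Step 2**
Reactants: 4 2-methoxy-1-(2,3,4,5-tetramethoxyphenyl)ethan-1-one
Product: 5 1-(2-hydroxy-3,4,5-trimethoxyphenyl)-2-methoxyethan-1-one
Conditions: BCl3 (1.2 equiv, 1 M in CH2Cl2), CH2Cl2, −78 → 0 °C; then H2O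
Reagents that add atoms: none
Why: Boron chelated between the ketone oxygen and the ortho-methoxy oxygen (six-membered chelate) activates only that aryl methyl ether for chloride attack at methyl (chelation-controlled ortho-demethylation), while the other three aryl ethers and the aliphatic α-methoxy group, which would have to leave as an alkoxide, survive at low temperature.

**Step 3**
Reactants: 5 1-(2-hydroxy-3,4,5-trimethoxyphenyl)-2-methoxyethan-1-one; 6 3-methoxybenzoyl chloride
Product: 8 3,6,7,8-tetramethoxy-2-(3-methoxyphenyl)-4H-chromen-4-one, via 1,3-diketone 7 (not isolated)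
Conditions: LiN(SiMe3)2 (3.3 equiv), THF, −78 → −10 °C; 6 (1.05 equiv), −78 °C → rt; AcOH quench, evaporate; then AcOH, H2SO4 (cat.), 95 °C
Reagents that add atoms: none
Why: Claisen-type C-aroylation of the phenoxide/enolate dianion (the direct variant of the Baker–Venkataraman route; any O-aroyl ester rearranges to the same diketone under the excess base) is followed by acid-catalysed addition of the phenol to the aroyl carbonyl and dehydration, which closes ring C with the 3-OMe in place and destroys the CH(OMe) centre of 7.

**Step 4**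
Reactants: 8 3,6,7,8-tetramethoxy-2-(3-methoxyphenyl)-4H-chromen-4-one
Product: 11 emmaosunin, via C5-aryllithium 9 (not isolated), via lithium arylborate 10 (not isolated)
Conditions: B(OiPr)3 (2 equiv), LiTMP (lithium 2,2,6,6-tetramethylpiperidide, 1.5 equiv), THF, −78 → −40 °C; then AcOH, 30% aq. H2O2, 0 °C → rt
Reagents that add atoms: hydrogen peroxide, OO
Why: Proposed new method: carbonyl-directed peri-lithiation of a 2,3-disubstituted chromone with in-situ borate trapping and oxidative work-up as a one-flask C5–H hydroxylation; the strongly Lewis-basic pyranone carbonyl binds LiTMP and delivers it to the only C–H of ring A, which the flanking 6-OMe acidifies further (two cooperating directing groups, five-membered O–Li–C chelate), the usual chromone metalation sites C2 and C3 are blocked, the fleeting aryllithium 9 is captured at once by B(OiPr)3 before it can add to a chromone carbonyl, and the peroxide-induced 1,2-shift of aryl from boron to oxygen sets the C5–O bond exactly where the metal sat, giving the hydrogen-bonded 5-OH directly; the closest known reaction types are amide-base lithiation–borylation–oxidation of flavones at C3 and the LiTMP/B(OiPr)3 in-situ-trap ortho-borylation of benzoate esters; no stereocentre is formed.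

**Compound list**
1 | 1,2,3,4-tetramethoxybenzene | COc1ccc(OC)c(OC)c1OC | starting material
2 | N,2-dimethoxy-N-methylacetamide | COCC(=O)N(C)OC | starting material
3 | (2,3,4,5-tetramethoxyphenyl)lithium (not isolated) | [Li]c1cc(OC)c(OC)c(OC)c1OC | intermediate
4 | 2-methoxy-1-(2,3,4,5-tetramethoxyphenyl)ethan-1-one | COCC(=O)c1cc(OC)c(OC)c(OC)c1OC | intermediate
5 | 1-(2-hydroxy-3,4,5-trimethoxyphenyl)-2-methoxyethan-1-one | COCC(=O)c1cc(OC)c(OC)c(OC)c1O | intermediate
6 | 3-methoxybenzoyl chloride | COc1cccc(C(Cl)=O)c1 | starting material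
7 | 1-(2-hydroxy-3,4,5-trimethoxyphenyl)-2-methoxy-3-(3-methoxyphenyl)propane-1,3-dione (racemic, enolisable, not isolated) | COc1cccc(C(=O)C(OC)C(=O)c2cc(OC)c(OC)c(OC)c2O)c1 | intermediate
8 | 3,6,7,8-tetramethoxy-2-(3-methoxyphenyl)-4H-chromen-4-one | COc1cccc(-c2oc3c(OC)c(OC)c(OC)cc3c(=O)c2OC)c1 | intermediate
9 | [3,6,7,8-tetramethoxy-2-(3-methoxyphenyl)-4-oxo-4H-chromen-5-yl]lithium (not isolated) | COc1cccc(-c2oc3c(OC)c(OC)c(OC)c([Li])c3c(=O)c2OC)c1 | intermediate
10 | lithium triisopropoxy[3,6,7,8-tetramethoxy-2-(3-methoxyphenyl)-4-oxo-4H-chromen-5-yl]borate (not isolated) | [Li+].COc1cccc(-c2oc3c(OC)c(OC)c(OC)c([B-](OC(C)C)(OC(C)C)OC(C)C)c3c(=O)c2OC)c1 | intermediate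
11 | emmaosunin, 5-hydroxy-3,6,7,8-tetramethoxy-2-(3-methoxyphenyl)-4H-chromen-4-one (achiral) | COc1cccc(-c2oc3c(OC)c(OC)c(OC)c(O)c3c(=O)c2OC)c1 | target

**Totals**
Total step count: 4. Longest linear sequence: 4.

**Steps most likely to fail**

Step 4 (the proposed new step). The risks are competing lithiation at C2' of ring B (between the 3'-OMe and the chromone), attack of the aryllithium on a chromone carbonyl, and a sluggish deprotonation. The fallback sets out from 8 and comes back at 11, and uses the known ketone-directed C5 hydroxylation of flavones. Compound 8 is heated with [RuCl2(p-cymene)]2 (divalent ruthenium, 5 mol %) and the trivalent-iodine oxidant PhI(OCOCF3)2 in CF3CO2H/(CF3CO)2O at 80 °C. Carbonyl-directed ruthenation of C5–H and C–O bond formation give 3,6,7,8-tetramethoxy-2-(3-methoxyphenyl)-4-oxo-4H-chromen-5-yl 2,2,2-trifluoroacetate F1. Work-up with aq. NaHCO3/MeOH hydrolyses it to 11. This replaces stoichiometric deprotonation by catalytic C–H activation under acidic, oxidising conditions.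

Step 3. The risks are O- versus C-aroylation of the hindered α-methoxy enolate and incomplete cyclodehydration. The fallback sets out from 5 and comes back at 8, and changes the ring closure from a dehydration to an oxidative C–O cyclisation. Claisen–Schmidt condensation of 5 with 3-methoxybenzaldehyde (KOH, EtOH, rt) gives (Z)-1-(2-hydroxy-3,4,5-trimethoxyphenyl)-2-methoxy-3-(3-methoxyphenyl)prop-2-en-1-one F2. Heating F2 with catalytic I2 in DMSO at 130 °C closes and dehydrogenates it to 8.

Step 2. The risks are cleavage of the α-methoxy group or of a second aryl ether by BCl3. The fallback sets out from 1 and comes back at 8, replacing steps 1 to 3, and brings the 3-OMe in only after ring C exists. Friedel–Crafts acetylation of 1 (acetyl chloride, AlCl3, CH2Cl2, 0 °C → rt) gives 1-(2,3,4,5-tetramethoxyphenyl)ethan-1-one F3, not isolated. F3 loses its ortho methyl group in the same flask to give 1-(2-hydroxy-3,4,5-trimethoxyphenyl)ethan-1-one F4. Claisen–Schmidt condensation of F4 with 3-methoxybenzaldehyde (KOH, EtOH) gives (E)-1-(2-hydroxy-3,4,5-trimethoxyphenyl)-3-(3-methoxyphenyl)prop-2-en-1-one F5. Algar–Flynn–Oyamada oxidation of F5 (H2O2, NaOH, MeOH, 0 °C → rt) gives 3-hydroxy-6,7,8-trimethoxy-2-(3-methoxyphenyl)-4H-chromen-4-one F6; the chalcone has no 6'-substituent, so the flavonol and not the aurone is expected. Methylation of F6 (MeI, K2CO3, acetone, reflux) gives 8.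

**Further compounds**
F1 | step 4 | 3,6,7,8-tetramethoxy-2-(3-methoxyphenyl)-4-oxo-4H-chromen-5-yl 2,2,2-trifluoroacetate | COc1cccc(-c2oc3c(OC)c(OC)c(OC)c(OC(=O)C(F)(F)F)c3c(=O)c2OC)c1
F2 | step 3 | (Z)-1-(2-hydroxy-3,4,5-trimethoxyphenyl)-2-methoxy-3-(3-methoxyphenyl)prop-2-en-1-one | COc1cccc(/C=C(\OC)C(=O)c2cc(OC)c(OC)c(OC)c2O)c1
F3 | step 2 | 1-(2,3,4,5-tetramethoxyphenyl)ethan-1-one | CC(=O)c1cc(OC)c(OC)c(OC)c1OC
F4 | step 2 | 1-(2-hydroxy-3,4,5-trimethoxyphenyl)ethan-1-one | CC(=O)c1cc(OC)c(OC)c(OC)c1O
F5 | step 2 | (E)-1-(2-hydroxy-3,4,5-trimethoxyphenyl)-3-(3-methoxyphenyl)prop-2-en-1-one | COc1cccc(/C=C/C(=O)c2cc(OC)c(OC)c(OC)c2O)c1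
F6 | step 2 | 3-hydroxy-6,7,8-trimethoxy-2-(3-methoxyphenyl)-4H-chromen-4-one | COc1cccc(-c2oc3c(OC)c(OC)c(OC)cc3c(=O)c2O)c1
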